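**Retrosynthetic overview**
1. Target 27 ⇐ tricyclic dienone ester 21: the C7=C8 alkene is functionalised last (syn-dihydroxylation anti to the 9-ester, cyclic sulfate, SN2 by angelate at C8 while the sulfate masks O7).
2. 21 ⇐ cis-fused hydroazulenone lactol 16: key intramolecular diazoalkane–ketone one-carbon ring expansion (C11 inserted into C1–C10, 1,2-shift of C10) turns the cyclopentenone into the cyclohexenone and closes the cyclobutane at once.
3. 16 ⇐ diene 12 ⇐ cyclopentenone 9: seven-membered ring by RCM; C9/C10 by acrolein aldol then methylation; C5 corrected thermodynamically through the lactol.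
4. 9 ⇐ ketal ketone 4 + nitrodiene 3: enantioselective Michael addition, MeLi addition/dehydration (carbonyl transposition), Nef acetalisation; 3 ⇐ 1 + 2.
5. Ring order: five-membered ring (bought) → seven (RCM) → four and six together (ring expansion).

Assumption: atoms are referred to by longipinane numbers throughout (C1 ketone, C2=C3 with Me on C3, C4/C11 bridgeheads, C5, C6 = CMe2, C7–C9 oxygenated, C10 quaternary C–Me), also in precursors; 1 (0.5 M in THF) and 4 are taken as catalogue items.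

**Route**

Step 1
Reactants: 1 prenylmagnesium chloride; 2 (E)-N,N-dimethyl-2-nitroethen-1-amine
Product: 3 (E)-3,3-dimethyl-1-nitropenta-1,4-diene
Conditions: THF, −78 → 0 °C; 1 M HCl work-up
Reagents that add atoms: none
Why: Addition–elimination of the allylic Grignard reagent to the nitroenamine (Severin nitro-olefination) goes through the γ-carbon of the prenyl unit (SE2′), so the quaternary reverse-prenyl carbon C6 is made directly and loss of dimethylamine gives the (E)-nitroalkene.

Step 2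
Reactants: 4 1,4-dioxaspiro[4.4]nonan-7-one; 3 (E)-3,3-dimethyl-1-nitropenta-1,4-diene
Product: 5 (8R)-8-[(2S)-3,3-dimethyl-1-nitropent-4-en-2-yl]-1,4-dioxaspiro[4.4]nonan-7-one
Conditions: 1-[3,5-bis(trifluoromethyl)phenyl]-3-[(2R)-pyrrolidin-2-ylmethyl]thiourea (15 mol%), PhCO2H (15 mol%), 4 (3 equiv), toluene, 23 °C
Reagents that add atoms: none
Why: Enamine-catalysed asymmetric Michael addition of a cyclic ketone to a nitroalkene, in which the (R)-pyrrolidine–thiourea forms the enamine away from the ketal and delivers the hydrogen-bonded nitroalkene through the usual synclinal transition state, fixing the ring α-carbon (C4, the control centre for all later stereocentres) as R and giving the syn adduct at C5, a centre that is corrected in step 7.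

Step 3
Reactants: 5 (8R)-8-[(2S)-3,3-dimethyl-1-nitropent-4-en-2-yl]-1,4-dioxaspiro[4.4]nonan-7-one
Product: 7 (4R)-4-[(2S)-3,3-dimethyl-1-nitropent-4-en-2-yl]-3-methylcyclopent-2-en-1-one, via carbinol ketal 6 (not isolated)
Conditions: MeLi (2.3 equiv), CeCl3, THF, −78 °C; AcOH; then 2 M HCl, THF, 23 °C
Reagents that add atoms: methyllithium, C[Li]
Why: 1,2-Addition of the organocerium reagent to the ketone (the first equivalent only deprotonates the nitro group), then acid hydrolysis of the ketal and dehydration of the β-hydroxy ketone, gives the 3-methyl enone with the side chain fixed at C4 (a Stork–Danheiser-type carbonyl transposition) and leaves no new lasting stereocentre.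

Step 4
Reactants: 7 (4R)-4-[(2S)-3,3-dimethyl-1-nitropent-4-en-2-yl]-3-methylcyclopent-2-en-1-one
Product: 9 (4R)-4-[(2S)-1,1-dimethoxy-3,3-dimethylpent-4-en-2-yl]-3-methylcyclopent-2-en-1-one, via sodium nitronate 8 (not isolated)
Conditions: NaOMe (1.05 equiv), MeOH, 0 °C; then into H2SO4/MeOH, −40 → 0 °C
Reagents that add atoms: methanol, CO
Why: Nef reaction of the primary nitronate in acidic methanol traps the aldehyde at once as its dimethyl acetal, so the future diazo carbon C11 survives the enolate chemistry that follows and no stereocentre is touched.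

Step 5
Reactants: 9 (4R)-4-[(2S)-1,1-dimethoxy-3,3-dimethylpent-4-en-2-yl]-3-methylcyclopent-2-en-1-one; 10 acrolein
Product: 12 (4R,5S)-4-[(2S)-1,1-dimethoxy-3,3-dimethylpent-4-en-2-yl]-5-[(1R)-1-hydroxyprop-2-en-1-yl]-3,5-dimethylcyclopent-2-en-1-one, via lithium aldolate 11 (not isolated)
Conditions: LDA (1.05 equiv), THF, −78 °C; 10; LDA (1.3 equiv); MeI, DMPU, −78 → −40 °C; aq NH4Cl
Reagents that add atoms: iodomethane, CI
Why: Kinetic α′-enolisation and a Zimmerman–Traxler aldol addition to acrolein anti to the C4 side chain (cyclic E-enolate gives the anti aldol, which sets C9 as R) are followed by C-methylation of the β-oxido enolate dianion (Fráter–Seebach-type alkylation), again anti to the C4 side chain, which moves the carbinol arm cis to that chain and sets the quaternary centre C10.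

Step 6
Reactants: 12 (4R,5S)-4-[(2S)-1,1-dimethoxy-3,3-dimethylpent-4-en-2-yl]-5-[(1R)-1-hydroxyprop-2-en-1-yl]-3,5-dimethylcyclopent-2-en-1-one
Product: 13 (3aR,4S,8R,8aS)-4-(dimethoxymethyl)-8-hydroxy-3,5,5,8a-tetramethyl-3a,4,5,8-tetrahydroazulen-1(8aH)-one
Conditions: Grubbs II (5 mol%), toluene (5 mM), 80 °C
Reagents that add atoms: none
Why: Ring-closing olefin metathesis of the two cis-disposed vinyl groups closes the cycloheptene (C7=C8) with loss of ethene, helped by the gem-dimethyl group, and forms no stereocentre.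

Step 7
Reactants: 13 (3aR,4S,8R,8aS)-4-(dimethoxymethyl)-8-hydroxy-3,5,5,8a-tetramethyl-3a,4,5,8-tetrahydroazulen-1(8aH)-one
Product: 16 bridged lactol (O9–C11 hemiacetal of 15), via (4S)-aldehyde 14 (not isolated), via (4R)-aldehyde 15 (not isolated)
Conditions: 2 M HCl, THF, 23 °C; then pyrrolidine (0.2 equiv), AcOH (0.2 equiv), 40 °C
Reagents that add atoms: water, O
Why: Acetal hydrolysis is followed by enamine-mediated epimerisation of the aldehyde α-carbon C5 under thermodynamic control, and only the epimer with the formyl group cis to the 9-hydroxyl (and hence cis to the C1 carbonyl) can leave the equilibrium as the six-membered lactol, which sets C5.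

Step 8
Reactants: 16 bridged lactol (O9–C11 hemiacetal of 15)
Product: 19 (4R,5S,9R,10R,11R)-9-hydroxylongipina-2,7-dien-1-one, via sulfonylhydrazone 17 (not isolated), via diazoalkane 18 (not isolated)
Conditions: 2-(CF3)C6H4SO2NHNH2, MeOH, 23 °C; evaporate; NaH (1.05 equiv), THF, −40 → 40 °C
Reagents that add atoms: none
Why: Proposed new method: the non-stabilised diazoalkane carbon C11, released at low temperature from the N-triftosylhydrazone (Bamford–Stevens), is held 1,3-cis to the cyclopentenone carbonyl and adds to C1 (activated by the hydrogen bond from the 9-OH) to give a norbornane-type diazonium alkoxide in which N2 lies endo because the exo side is covered by the seven-membered ring, so the antiperiplanar, electron-rich C1–C10 bond migrates to C11 with loss of N2 (retention at C10, inversion at C11, which sets C11 as R), expanding the cyclopentenone to the cyclohexenone and closing the cyclobutane, with the strain paid for by C=O formation and N2 loss; the closest known reaction type is the intermolecular Tiffeneau–Demjanov/Büchner–Curtius–Schlotterbeck homologation of ketones with diazoalkanes, which has not been shown intramolecularly for a strained, bridged pinane-type ring.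

Step 9
Reactants: 19 (4R,5S,9R,10R,11R)-9-hydroxylongipina-2,7-dien-1-one; 20 3-methylbutanoyl chloride
Product: 21 (4R,5S,9R,10R,11R)-1-oxolongipina-2,7-dien-9-yl 3-methylbutanoate
Conditions: Et3N, DMAP (0.2 equiv), CH2Cl2, 0 → 23 °C
Reagents that add atoms: none
Why: DMAP-catalysed acylation (nucleophilic catalysis) of the hindered secondary allylic alcohol proceeds with retention at C9.

Step 10
Reactants: 21 (4R,5S,9R,10R,11R)-1-oxolongipina-2,7-dien-9-yl 3-methylbutanoate
Product: 22 (4R,5S,7S,8S,9S,10R,11R)-7,8-dihydroxy-1-oxolongipin-2-en-9-yl 3-methylbutanoate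
Conditions: OsO4 (5 mol%), NMO, acetone/H2O 4:1, 23 °C
Reagents that add atoms: N-methylmorpholine N-oxide, C[N+]1([O-])CCOCC1; water, O
Why: Upjohn syn-dihydroxylation takes the isolated C7=C8 alkene (the conjugated, trisubstituted C2=C3 is much slower) anti to the allylic 9α-acyloxy group (Kishi's rule), which gives the 7β,8β-diol.

Step 11
Reactants: 22 (4R,5S,7S,8S,9S,10R,11R)-7,8-dihydroxy-1-oxolongipin-2-en-9-yl 3-methylbutanoate
Product: 24 (4R,5S,7S,8R,9S,10R,11R)-1-oxo-7,8-(sulfonyldioxy)longipin-2-en-9-yl 3-methylbutanoate, via cyclic sulfite 23 (not isolated)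
Conditions: SOCl2, Et3N, CH2Cl2, 0 °C; then RuCl3 (1 mol%), NaIO4, MeCN/H2O, 0 °C
Reagents that add atoms: thionyl chloride, O=S(Cl)Cl; sodium periodate, [Na+].[O-]I(=O)(=O)=O
Why: Gao–Sharpless cyclic sulfate formation from the cis-diol (sulfite, then Ru-catalysed oxidation) activates both carbons with retention of configuration.

Step 12
Reactants: 24 (4R,5S,7S,8R,9S,10R,11R)-1-oxo-7,8-(sulfonyldioxy)longipin-2-en-9-yl 3-methylbutanoate; 25 angelic acid
Product: 27 (4R,5S,7S,8R,9S,10R,11R)-7-hydroxy-9-(3-methylbutanoyloxy)-1-oxolongipin-2-en-8-yl (Z)-2-methylbut-2-enoate, via caesium sulfate monoester 26 (not isolated)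
Conditions: Cs2CO3 (1 equiv), DMF, 23 °C; then 24, 50 °C; then H2SO4 (cat.), H2O (2 equiv), THF, 23 °C
Reagents that add atoms: none
Why: SN2 opening of the cyclic sulfate by caesium angelate at C8 (C7 is neopentyl and blocked) with inversion gives the 8α-angelate without activating the acid and hence without Z→E isomerisation, and acid hydrolysis of the remaining 7-sulfate monoester with S–O cleavage frees the 7β-OH with retention.

**Compound list**
1 | prenylmagnesium chloride (3-methylbut-2-en-1-ylmagnesium chloride) | CC(C)=CC[Mg]Cl | starting material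
2 | (E)-N,N-dimethyl-2-nitroethen-1-amine | CN(C)/C=C/[N+](=O)[O-] | starting material
3 | (E)-3,3-dimethyl-1-nitropenta-1,4-diene | C=CC(C)(C)/C=C/[N+](=O)[O-] | intermediate
4 | 1,4-dioxaspiro[4.4]nonan-7-one (cyclopentane-1,3-dione mono-ethylene ketal) | O=C1CCC2(C1)OCCO2 | starting material
5 | (8R)-8-[(2S)-3,3-dimethyl-1-nitropent-4-en-2-yl]-1,4-dioxaspiro[4.4]nonan-7-one | O=C1CC2(C[C@@H]1[C@H](C[N+](=O)[O-])C(C)(C)C=C)OCCO2 | intermediate
6 | (7R,8R)-8-[(2S)-3,3-dimethyl-1-nitropent-4-en-2-yl]-7-methyl-1,4-dioxaspiro[4.4]nonan-7-ol (carbinol ketal; major C7 epimer drawn) | C[C@@]1(O)CC2(C[C@@H]1[C@H](C[N+](=O)[O-])C(C)(C)C=C)OCCO2 | intermediate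
7 | (4R)-4-[(2S)-3,3-dimethyl-1-nitropent-4-en-2-yl]-3-methylcyclopent-2-en-1-one | CC1=CC(=O)C[C@@H]1[C@H](C[N+](=O)[O-])C(C)(C)C=C | intermediate
8 | sodium nitronate of 7 (aci-nitro salt at the side-chain C1) | CC1=CC(=O)C[C@@H]1[C@H](C=[N+]([O-])[O-])C(C)(C)C=C.[Na+] | intermediate
9 | (4R)-4-[(2S)-1,1-dimethoxy-3,3-dimethylpent-4-en-2-yl]-3-methylcyclopent-2-en-1-one | CC1=CC(=O)C[C@@H]1[C@H](C(OC)OC)C(C)(C)C=C | intermediate
10 | acrolein (prop-2-enal) | C=CC=O | starting material
11 | lithium (1R)-1-[(1R,5S)-5-[(2S)-1,1-dimethoxy-3,3-dimethylpent-4-en-2-yl]-4-methyl-2-oxocyclopent-3-en-1-yl]prop-2-en-1-olate (lithium aldolate) | C=C[C@@H]([O-])[C@@H]1C(=O)C=C(C)[C@H]1[C@H](C(OC)OC)C(C)(C)C=C.[Li+] | intermediate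
12 | (4R,5S)-4-[(2S)-1,1-dimethoxy-3,3-dimethylpent-4-en-2-yl]-5-[(1R)-1-hydroxyprop-2-en-1-yl]-3,5-dimethylcyclopent-2-en-1-one | C=C[C@@H](O)[C@@]1(C)C(=O)C=C(C)[C@H]1[C@H](C(OC)OC)C(C)(C)C=C | intermediate
13 | (3aR,4S,8R,8aS)-4-(dimethoxymethyl)-8-hydroxy-3,5,5,8a-tetramethyl-3a,4,5,8-tetrahydroazulen-1(8aH)-one | O[C@@H]1C=CC(C)(C)[C@@H](C(OC)OC)[C@@H]2C(C)=CC(=O)[C@]12C | intermediate
14 | (3aR,4S,8R,8aS)-8-hydroxy-3,5,5,8a-tetramethyl-1-oxo-1,3a,4,5,8,8a-hexahydroazulene-4-carbaldehyde | O[C@@H]1C=CC(C)(C)[C@@H](C=O)[C@@H]2C(C)=CC(=O)[C@]12C | intermediate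
15 | (3aR,4R,8R,8aS)-8-hydroxy-3,5,5,8a-tetramethyl-1-oxo-1,3a,4,5,8,8a-hexahydroazulene-4-carbaldehyde | O[C@@H]1C=CC(C)(C)[C@H](C=O)[C@@H]2C(C)=CC(=O)[C@]12C | intermediate
16 | bridged lactol of 15 (cyclic hemiacetal between the formyl carbon C11 and O9; anomer mixture, one anomer drawn) | O[C@@H]1O[C@@H]2C=CC(C)(C)[C@H]1[C@@H]3C(C)=CC(=O)[C@]23C | intermediate
17 | N'-[(E)-((3aR,4R,8R,8aS)-8-hydroxy-3,5,5,8a-tetramethyl-1-oxo-1,3a,4,5,8,8a-hexahydroazulen-4-yl)methylidene]-2-(trifluoromethyl)benzenesulfonohydrazide | O[C@@H]1C=CC(C)(C)[C@H](/C=N/NS(=O)(=O)c3ccccc3C(F)(F)F)[C@@H]2C(C)=CC(=O)[C@]12C | intermediate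
18 | (3aR,4R,8R,8aS)-4-(diazomethyl)-8-hydroxy-3,5,5,8a-tetramethyl-3a,4,5,8-tetrahydroazulen-1(8aH)-one | O[C@@H]1C=CC(C)(C)[C@H](C=[N+]=[N-])[C@@H]2C(C)=CC(=O)[C@]12C | intermediate
19 | (4R,5S,9R,10R,11R)-9-hydroxylongipina-2,7-dien-1-one | O[C@@H]1C=CC(C)(C)[C@@H]2[C@H]3C(=O)C=C(C)[C@@H]2[C@@]13C | intermediate
20 | 3-methylbutanoyl chloride (isovaleryl chloride) | CC(C)CC(Cl)=O | starting material
21 | (4R,5S,9R,10R,11R)-1-oxolongipina-2,7-dien-9-yl 3-methylbutanoate | CC(C)CC(=O)O[C@@H]1C=CC(C)(C)[C@@H]2[C@H]3C(=O)C=C(C)[C@@H]2[C@@]13C | intermediate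
22 | (4R,5S,7S,8S,9S,10R,11R)-7,8-dihydroxy-1-oxolongipin-2-en-9-yl 3-methylbutanoate (7β,8β-diol) | CC(C)CC(=O)O[C@@H]1[C@@H](O)[C@@H](O)C(C)(C)[C@@H]2[C@H]3C(=O)C=C(C)[C@@H]2[C@@]13C | intermediate
23 | 7β,8β-cyclic sulfite of 22 (sulfur epimers) | CC(C)CC(=O)O[C@@H]1[C@H]2OS(=O)O[C@H]2C(C)(C)[C@@H]3[C@H]4C(=O)C=C(C)[C@@H]3[C@@]14C | intermediate
24 | (4R,5S,7S,8R,9S,10R,11R)-1-oxo-7,8-(sulfonyldioxy)longipin-2-en-9-yl 3-methylbutanoate (7β,8β-cyclic sulfate) | CC(C)CC(=O)O[C@@H]1[C@H]2OS(=O)(=O)O[C@H]2C(C)(C)[C@@H]3[C@H]4C(=O)C=C(C)[C@@H]3[C@@]14C | intermediate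
25 | angelic acid ((Z)-2-methylbut-2-enoic acid) | C/C=C(/C)C(=O)O | starting material
26 | caesium (4R,5S,7S,8S,9S,10R,11R)-8-[(Z)-2-methylbut-2-enoyloxy]-9-(3-methylbutanoyloxy)-1-oxolongipin-2-en-7-yl sulfate | C/C=C(/C)C(=O)O[C@@H]1[C@@H](OS(=O)(=O)[O-])C(C)(C)[C@@H]2[C@H]3C(=O)C=C(C)[C@@H]2[C@@]3(C)[C@@H]1OC(=O)CC(C)C.[Cs+] | intermediate
27 | (4R,5S,7S,8R,9S,10R,11R)-7-hydroxy-9-(3-methylbutanoyloxy)-1-oxolongipin-2-en-8-yl (Z)-2-methylbut-2-enoate (CNP0151972.1) | C/C=C(/C)C(=O)O[C@@H]1[C@@H](O)C(C)(C)[C@@H]2[C@H]3C(=O)C=C(C)[C@@H]2[C@@]3(C)[C@@H]1OC(=O)CC(C)C | target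

**Count and risks**

Total steps: 12. Longest linear sequence: 12 steps (1 → 3 → 5 → 7 → 9 → 12 → 13 → 16 → 19 → 21 → 22 → 24 → 27).

Steps most likely to fail:

Step 8 (the proposed ring expansion). The diazoalkane may lose N2 to a carbene (1,2-H shift to an alkene), the vinyl carbon C2 may migrate instead of C10 (giving a norbornenone), or a pyrazoline may form. Fallback with known selenium chemistry, setting out from lactol 16 and returning at 19: benzeneselenol with BF3·OEt2 opens 16 to the hydroxy bis(phenylselanyl)acetal F1. n-BuLi (2.1 equiv, THF, −78 °C) deprotonates the alcohol and effects selenium–lithium exchange, and the α-selanylalkyllithium adds to the C1 carbonyl to give the β-hydroxy selenide F2. AgBF4 on alumina then makes selenium a leaving group, and the pinacol-type shift of the more substituted carbon C10 (Krief-type ketone homologation) gives 19.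

Step 5 (aldol, then dianion methylation in one flask). Retro-aldol, O-methylation or γ-deprotonation may compete. Fallback that makes the two C–C bonds in separate steps with the carbinol masked, setting out from 9 and 10 and returning at 12: LDA and acrolein followed by a proton quench give the aldol F3; TESOTf/2,6-lutidine gives the silyl ether F4; LDA then MeI gives the quaternary silyl ether F5 (methyl anti to the C4 chain as before); HF·pyridine returns 12.

Step 12 (SN2 by angelate at the hindered C8). The 9-isovalerate may take part as a neighbouring group, or the displacement may be too slow.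

Further compounds
F1 | step 8 | (3aR,4R,8R,8aS)-4-[bis(phenylselanyl)methyl]-8-hydroxy-3,5,5,8a-tetramethyl-3a,4,5,8-tetrahydroazulen-1(8aH)-one | O[C@@H]1C=CC(C)(C)[C@H](C([Se]c3ccccc3)[Se]c4ccccc4)[C@@H]2C(C)=CC(=O)[C@]12C
F2 | step 8 | β-hydroxy selenide with the C1–C11 bond formed and C1–C10 still intact (1,9-dihydroxy-11-endo-phenylselanyl norbornene-fused cycloheptene) | O[C@@H]1C=CC(C)(C)[C@@H]2[C@@H]([Se]c4ccccc4)[C@@]3(O)C=C(C)[C@@H]2[C@@]13C
F3 | step 5 | (4S,5R)-4-[(2S)-1,1-dimethoxy-3,3-dimethylpent-4-en-2-yl]-5-[(1R)-1-hydroxyprop-2-en-1-yl]-3-methylcyclopent-2-en-1-one | C=C[C@@H](O)[C@@H]1C(=O)C=C(C)[C@H]1[C@H](C(OC)OC)C(C)(C)C=C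
F4 | step 5 | triethylsilyl ether of F3 | C=C[C@@H](O[Si](CC)(CC)CC)[C@@H]1C(=O)C=C(C)[C@H]1[C@H](C(OC)OC)C(C)(C)C=C
F5 | step 5 | triethylsilyl ether of 12 | C=C[C@@H](O[Si](CC)(CC)CC)[C@@]1(C)C(=O)C=C(C)[C@H]1[C@H](C(OC)OC)C(C)(C)C=C
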